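**Retrosynthetic overview**
1. The target is a central benzene ring (labels: C1 and C3 carry the CH2–pyranone arms, C2, C4 and C6 the hydroxyls, C5 the isobutyryl group); the last operation is cleavage of four methyl ethers.
2. The strategy rests on the ortho-hydroxyaryl ketone of that ring, the isobutyryl group on C5 beside the hydroxyl on C6: the C5–C(acyl) and C6–O bonds are cut together, back to a C5≡C6 aryne (from a C5–SiMe3/C6–OTf pair) and isobutyric acid.
3. The two ArCH2–C3(pyranone) bonds are made earlier, by double reductive alkylation of the 4-hydroxypyranone with a 2,4-diformyl silylaryl triflate.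
4. The silylaryl triflate core comes from 4-hydroxy-2,6-dimethoxybenzaldehyde by ortho-formylation, bromination of the last ring C–H, acetal masking, retro-Brook shift and triflation.
5. Ring order: the pyranone ring is closed first (lactonisation of a 3,5-dioxo ester), the benzene ring is bought, and the key step closes no ring.

Key step: step 10

Remarks on the chemistry: the target has no stereocentre, so none has to be set. Atom labels C1–C6 are those of the overview; systematic names use their own locants. It is assumed that in the double reductive alkylation the aldehyde beside the triflate reacts first; this order has no effect on the product.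

**Step 1**
Reactants: 1 methyl 3-oxopentanoate; 2 N-methoxy-N-methylpropanamide
Product: 3 methyl 4-methyl-3,5-dioxoheptanoate (racemic at C4, largely enolised)
Conditions: LiN(i-Pr)2 (LDA, 2.2 equiv), THF, −78 → 0 °C; 2, −78 → 0 °C; aq. HCl
Reagents that add atoms: none
Why: The dianion of the β-keto ester reacts at its more basic γ-carbon, and the Weinreb amide stops at the chelated tetrahedral adduct until work-up, so a single propanoyl group is introduced (γ-acylation of a Huckin–Weiler dianion).

**Step 2**
Reactants: 3 methyl 4-methyl-3,5-dioxoheptanoate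
Product: 4 6-ethyl-4-hydroxy-5-methyl-2H-pyran-2-one
Conditions: DBU (1.5 equiv), toluene, reflux; aq. HCl
Reagents that add atoms: none
Why: DBU enolises the triketide and the enol oxygen of the C5 ketone attacks the methyl ester in a 6-exo-trig lactonisation, the usual closure of 3,5-dioxo esters to 4-hydroxy-2-pyranones.

**Step 3**
Reactants: 5 4-hydroxy-2,6-dimethoxybenzaldehyde
Product: 6 4-hydroxy-2,6-dimethoxybenzene-1,3-dicarbaldehyde
Conditions: MgCl2, Et3N, (CH2O)n, MeCN, reflux; aq. HCl
Reagents that add atoms: paraformaldehyde (formaldehyde), C=O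
Why: Casnati–Skattebøl formylation: the magnesium phenoxide delivers formaldehyde only ortho to the hydroxyl, the two ortho carbons of 5 are equivalent, and the new formyl group deactivates the ring against a second reaction.

**Step 4**
Reactants: 6 4-hydroxy-2,6-dimethoxybenzene-1,3-dicarbaldehyde
Product: 7 5-bromo-4-hydroxy-2,6-dimethoxybenzene-1,3-dicarbaldehyde
Conditions: NBS (1.05 equiv), MeCN, 0 °C → rt
Reagents that add atoms: N-bromosuccinimide, O=C1CCC(=O)N1Br
Why: Electrophilic aromatic bromination at the only ring C–H, which is ortho or para to all three oxygen substituents and meta to both formyl groups.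

**Step 5**
Reactants: 7 5-bromo-4-hydroxy-2,6-dimethoxybenzene-1,3-dicarbaldehyde
Product: 8 2-bromo-4,6-di(1,3-dioxolan-2-yl)-3,5-dimethoxyphenol
Conditions: HOCH2CH2OH (10 equiv), p-TsOH·H2O (5 mol %), benzene, Dean–Stark reflux; Et3N quench
Reagents that add atoms: ethylene glycol, OCCO
Why: Acid-catalysed acetalisation driven by azeotropic removal of water masks both aldehydes as dioxolanes, which are inert to the organolithium of the next step.

**Step 6**
Reactants: 8 2-bromo-4,6-di(1,3-dioxolan-2-yl)-3,5-dimethoxyphenol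
Product: 11 2,4-di(1,3-dioxolan-2-yl)-3,5-dimethoxy-6-(trimethylsilyl)phenyl trifluoromethanesulfonate, via aryl trimethylsilyl ether 9 (not isolated), via lithium 2-silylphenoxide 10 (not isolated)
Conditions: (Me3Si)2NH, THF, 65 °C, then evaporate; n-BuLi (1.1 equiv), THF, −78 °C; PhNTf2 (1.2 equiv), −78 °C → rt; aq. NH4Cl
Reagents that add atoms: hexamethyldisilazane, C[Si](C)(C)N[Si](C)(C)C; N-phenylbis(trifluoromethanesulfonimide), O=S(=O)(N(c1ccccc1)S(=O)(=O)C(F)(F)F)C(F)(F)F
Why: Silylation of the phenol, bromine–lithium exchange (faster than any deprotonation at −78 °C) and a 1,3 O→C retro-Brook shift move the silyl group to the carbon that bore bromine, and the lithium phenoxide set free is the only oxygen that the triflimide can sulfonylate, so silicon and triflate end up on neighbouring carbons.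

**Step 7**
Reactants: 11 2,4-di(1,3-dioxolan-2-yl)-3,5-dimethoxy-6-(trimethylsilyl)phenyl trifluoromethanesulfonate
Product: 12 2,4-diformyl-3,5-dimethoxy-6-(trimethylsilyl)phenyl trifluoromethanesulfonate
Conditions: PPTS (cat.), acetone/H2O, rt
Reagents that add atoms: water, O
Why: The dioxolanes of these doubly ortho-oxygenated benzaldehydes ionise to stabilised oxocarbenium ions under weak acid (acetal hydrolysis), conditions under which the aryl C–Si bond beside the electron-withdrawing triflate is not protodesilylated.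

**Step 8**
Reactants: 12 2,4-diformyl-3,5-dimethoxy-6-(trimethylsilyl)phenyl trifluoromethanesulfonate; 4 6-ethyl-4-hydroxy-5-methyl-2H-pyran-2-one (2.2 equiv)
Product: 16 2,4-bis[(6-ethyl-4-hydroxy-5-methyl-2-oxo-2H-pyran-3-yl)methyl]-3,5-dimethoxy-6-(trimethylsilyl)phenyl trifluoromethanesulfonate, via first arylidene 13 (not isolated), via mono-arm aldehyde 14 (not isolated), via second arylidene 15 (not isolated)
Conditions: Hantzsch ester (diethyl 2,6-dimethyl-1,4-dihydropyridine-3,5-dicarboxylate, 2.4 equiv), L-proline (20 mol %), CH2Cl2, rt → 40 °C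
Reagents that add atoms: none
Why: Three-component reductive alkylation: proline-catalysed Knoevenagel condensation of each aldehyde with the acidic C3–H of the pyranone gives an arylidene that the Hantzsch ester reduces at once by conjugate hydride transfer, so that only C-benzylation should occur and a second pyranone cannot add.

**Step 9**
Reactants: 16 2,4-bis[(6-ethyl-4-hydroxy-5-methyl-2-oxo-2H-pyran-3-yl)methyl]-3,5-dimethoxy-6-(trimethylsilyl)phenyl trifluoromethanesulfonate
Product: 17 2,4-bis[(6-ethyl-4-methoxy-5-methyl-2-oxo-2H-pyran-3-yl)methyl]-3,5-dimethoxy-6-(trimethylsilyl)phenyl trifluoromethanesulfonate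
Conditions: Me2SO4 (2.5 equiv), K2CO3 (3 equiv), acetone, rt
Reagents that add atoms: dimethyl sulfate, COS(=O)(=O)OC
Why: O-Methylation of the potassium salts of the two vinylogous acids with the hard electrophile dimethyl sulfate should give the 4-methoxy-2-pyranones, and carbonate in acetone at room temperature leaves the silylaryl triflate untouched.

**Step 10**
Reactants: 17 2,4-bis[(6-ethyl-4-methoxy-5-methyl-2-oxo-2H-pyran-3-yl)methyl]-3,5-dimethoxy-6-(trimethylsilyl)phenyl trifluoromethanesulfonate; 18 isobutyric acid (2 equiv)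
Product: 21 1-{2-hydroxy-4,6-dimethoxy-3,5-bis[(6-ethyl-4-methoxy-5-methyl-2-oxo-2H-pyran-3-yl)methyl]phenyl}-2-methylpropan-1-one, via aryne 19 (not isolated), via caesium aryl anion 20 (not isolated)
Conditions: 18 pre-stirred with CsF (6 equiv) in toluene; 17, 125 °C, sealed tube; aq. NH4Cl
Reagents that add atoms: none
Why: Fluoride attacks silicon and the triflate leaves, giving the pentasubstituted C5≡C6 aryne 19; isobutyrate oxygen adds to C6, and the aryl anion 20 left at C5 attacks the carbonyl of the new aryl ester through a four-centre transition structure that collapses to the C5 ketone and the C6 phenoxide, a formal insertion of the aryne into the O–C(acyl) bond. The closest known reaction type is the fluoride-induced addition of carboxylic acids to arynes from ortho-silylaryl triflates, which gives ortho-hydroxyaryl ketones in hot toluene. No ring is closed and no stereocentre is formed. The step needs regioselectivity (oxygen at C6, acyl at C5) and chemoselectivity (acyl shift rather than protonation of 20, and the external carboxylate rather than an oxygen of the arms as the nucleophile). The C4 methoxy group secures the first: its inductive pull makes C6 the more electrophilic aryne carbon and places the developing negative charge at C5 beside oxygen, which should outweigh the steric demand of the C1 benzylic arm. Methyl caps on both pyranone oxygens, an excess of carboxylate, a non-protic solvent and high temperature serve the second.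

**Step 11**
Reactants: 21 1-{2-hydroxy-4,6-dimethoxy-3,5-bis[(6-ethyl-4-methoxy-5-methyl-2-oxo-2H-pyran-3-yl)methyl]phenyl}-2-methylpropan-1-one
Product: 22 1-{2,4,6-trihydroxy-3,5-bis[(6-ethyl-4-hydroxy-5-methyl-2-oxo-2H-pyran-3-yl)methyl]phenyl}-2-methylpropan-1-one (target)
Conditions: BBr3 (10 equiv), CH2Cl2, −78 → 0 °C; MeOH then H2O, 0 °C
Reagents that add atoms: none
Why: BBr3 coordinates each ether oxygen and bromide removes the methyl group by SN2 (Lewis-acid ether cleavage), the C4 methoxy being helped by chelation to the ketone and the pyranone methyl ethers reacting as vinylogous esters; low temperature and a cold quench limit acid-induced cyclodehydration between a phenol and a pyranone hydroxyl.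

**Compound list**
1 | methyl 3-oxopentanoate | CCC(=O)CC(=O)OC | starting material
2 | N-methoxy-N-methylpropanamide | CCC(=O)N(C)OC | starting material
3 | methyl 4-methyl-3,5-dioxoheptanoate (racemic, enolisable C4) | CCC(=O)C(C)C(=O)CC(=O)OC | intermediate
4 | 6-ethyl-4-hydroxy-5-methyl-2H-pyran-2-one | CCc1oc(=O)cc(O)c1C | intermediate
5 | 4-hydroxy-2,6-dimethoxybenzaldehyde | COc1cc(O)cc(OC)c1C=O | starting material
6 | 4-hydroxy-2,6-dimethoxybenzene-1,3-dicarbaldehyde | COc1cc(O)c(C=O)c(OC)c1C=O | intermediate
7 | 5-bromo-4-hydroxy-2,6-dimethoxybenzene-1,3-dicarbaldehyde | COc1c(Br)c(O)c(C=O)c(OC)c1C=O | intermediate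
8 | 2-bromo-4,6-di(1,3-dioxolan-2-yl)-3,5-dimethoxyphenol | COc1c(Br)c(O)c(C2OCCO2)c(OC)c1C1OCCO1 | intermediate
9 | [2-bromo-4,6-di(1,3-dioxolan-2-yl)-3,5-dimethoxyphenoxy]trimethylsilane (not isolated) | COc1c(Br)c(O[Si](C)(C)C)c(C2OCCO2)c(OC)c1C1OCCO1 | intermediate
10 | lithium 2,4-di(1,3-dioxolan-2-yl)-3,5-dimethoxy-6-(trimethylsilyl)phenoxide (not isolated) | [Li+].COc1c([Si](C)(C)C)c([O-])c(C2OCCO2)c(OC)c1C1OCCO1 | intermediate
11 | 2,4-di(1,3-dioxolan-2-yl)-3,5-dimethoxy-6-(trimethylsilyl)phenyl trifluoromethanesulfonate | COc1c([Si](C)(C)C)c(OS(=O)(=O)C(F)(F)F)c(C2OCCO2)c(OC)c1C1OCCO1 | intermediate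
12 | 2,4-diformyl-3,5-dimethoxy-6-(trimethylsilyl)phenyl trifluoromethanesulfonate | COc1c([Si](C)(C)C)c(OS(=O)(=O)C(F)(F)F)c(C=O)c(OC)c1C=O | intermediate
13 | 2-[(6-ethyl-5-methyl-2,4-dioxo-2H-pyran-3(4H)-ylidene)methyl]-4-formyl-3,5-dimethoxy-6-(trimethylsilyl)phenyl trifluoromethanesulfonate (not isolated; alkene geometry undefined, lost on reduction) | COc1c([Si](C)(C)C)c(OS(=O)(=O)C(F)(F)F)c(C=C2C(=O)C(C)=C(CC)OC2=O)c(OC)c1C=O | intermediate
14 | 2-[(6-ethyl-4-hydroxy-5-methyl-2-oxo-2H-pyran-3-yl)methyl]-4-formyl-3,5-dimethoxy-6-(trimethylsilyl)phenyl trifluoromethanesulfonate (not isolated) | COc1c([Si](C)(C)C)c(OS(=O)(=O)C(F)(F)F)c(Cc2c(O)c(C)c(CC)oc2=O)c(OC)c1C=O | intermediate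
15 | 4-[(6-ethyl-5-methyl-2,4-dioxo-2H-pyran-3(4H)-ylidene)methyl]-2-[(6-ethyl-4-hydroxy-5-methyl-2-oxo-2H-pyran-3-yl)methyl]-3,5-dimethoxy-6-(trimethylsilyl)phenyl trifluoromethanesulfonate (not isolated; alkene geometry undefined, lost on reduction) | COc1c([Si](C)(C)C)c(OS(=O)(=O)C(F)(F)F)c(Cc2c(O)c(C)c(CC)oc2=O)c(OC)c1C=C1C(=O)C(C)=C(CC)OC1=O | intermediate
16 | 2,4-bis[(6-ethyl-4-hydroxy-5-methyl-2-oxo-2H-pyran-3-yl)methyl]-3,5-dimethoxy-6-(trimethylsilyl)phenyl trifluoromethanesulfonate | COc1c([Si](C)(C)C)c(OS(=O)(=O)C(F)(F)F)c(Cc2c(O)c(C)c(CC)oc2=O)c(OC)c1Cc1c(O)c(C)c(CC)oc1=O | intermediate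
17 | 2,4-bis[(6-ethyl-4-methoxy-5-methyl-2-oxo-2H-pyran-3-yl)methyl]-3,5-dimethoxy-6-(trimethylsilyl)phenyl trifluoromethanesulfonate | COc1c(Cc2c(OC)c(C)c(CC)oc2=O)c(OC)c([Si](C)(C)C)c(OS(=O)(=O)C(F)(F)F)c1Cc1c(OC)c(C)c(CC)oc1=O | intermediate
18 | isobutyric acid (2-methylpropanoic acid) | CC(C)C(=O)O | starting material
19 | 3,5-bis[(6-ethyl-4-methoxy-5-methyl-2-oxo-2H-pyran-3-yl)methyl]-4,6-dimethoxy-1,2-didehydrobenzene, the C5≡C6 aryne (not isolated) | COC1=C(Cc2c(OC)c(C)c(CC)oc2=O)C(OC)=C(Cc2c(OC)c(C)c(CC)oc2=O)C#C1 | intermediate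
20 | caesium 2-(isobutyryloxy)aryl anion, carbanion at C5 beside the C4 methoxy group (not isolated) | [Cs+].COc1[c-]c(OC(=O)C(C)C)c(Cc2c(OC)c(C)c(CC)oc2=O)c(OC)c1Cc1c(OC)c(C)c(CC)oc1=O | intermediate
21 | 1-{2-hydroxy-4,6-dimethoxy-3,5-bis[(6-ethyl-4-methoxy-5-methyl-2-oxo-2H-pyran-3-yl)methyl]phenyl}-2-methylpropan-1-one | COc1c(Cc2c(OC)c(C)c(CC)oc2=O)c(OC)c(C(=O)C(C)C)c(O)c1Cc1c(OC)c(C)c(CC)oc1=O | intermediate
22 | 1-{2,4,6-trihydroxy-3,5-bis[(6-ethyl-4-hydroxy-5-methyl-2-oxo-2H-pyran-3-yl)methyl]phenyl}-2-methylpropan-1-one | CCc1oc(=O)c(Cc2c(O)c(Cc3c(O)c(C)c(CC)oc3=O)c(O)c(C(=O)C(C)C)c2O)c(O)c1C | target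

**Step count**
Total: 11 steps. Longest linear sequence: 9 steps (5 → 22, steps 3–11); the pyranone branch (steps 1–2) joins at step 8.

**Steps most likely to fail**

Step 10 (key step). The aryl anion may be protonated before the acyl shift, so that only O-arylation takes place. The aryne may be captured by a pyranone oxygen of the C1 arm before the carboxylate arrives. Fluoride may also be slow to reach the crowded C5 silicon. The fallback forms the C5–acyl bond by electrophilic acylation and sets out from 6. The reductive alkylation of step 8 (4, Hantzsch ester, L-proline) applied to 6 should give 2,4-bis[(6-ethyl-4-hydroxy-5-methyl-2-oxo-2H-pyran-3-yl)methyl]-3,5-dimethoxyphenol F1. Trimethylsilyldiazomethane in methanol/toluene should methylate only the two acidic pyranone hydroxyls and give 2,4-bis[(6-ethyl-4-methoxy-5-methyl-2-oxo-2H-pyran-3-yl)methyl]-3,5-dimethoxyphenol F2. Isobutyryl chloride with TiCl4 in CH2Cl2 (O-acylation and Fries shift, or direct Friedel–Crafts acylation) should then acylate the single free ring carbon, which lies ortho to the phenol, and the route is rejoined at 21.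

Step 8. Condensation at the two doubly ortho-substituted, electron-rich aldehydes may be slow, so that the reaction stalls after one arm or a second pyranone adds to an arylidene before hydride does. The fallback uses a benzylic cation instead of a Knoevenagel acceptor and sets out from 12. NaBH4 in MeOH/THF at 0 °C should give 2,4-bis(hydroxymethyl)-3,5-dimethoxy-6-(trimethylsilyl)phenyl trifluoromethanesulfonate F3. Warming F3 with 4 (2.2 equiv) in hexafluoroisopropanol, if needed with catalytic Sc(OTf)3, should ionise the 2,6-dioxygenated benzylic alcohols and benzylate C3 of the pyranone (dehydrative Friedel–Crafts-type alkylation of a cyclic 1,3-dicarbonyl). O-Benzylation is reversible under these conditions, the arene has no free position for self-condensation, and the route is rejoined at 16.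

Step 5. Acetalisation of the strongly conjugated, hydrogen-bonded aldehydes may stay incomplete, or the very labile acetals may hydrolyse during isolation. The fallback masks the aldehydes by reduction instead and sets out from 7. NaBH4 should give 2-bromo-4,6-bis(hydroxymethyl)-3,5-dimethoxyphenol F4, and hexamethyldisilazane its tris(trimethylsilyl) ether F5. n-BuLi at −78 °C should bring about bromine–lithium exchange and the retro-Brook shift from the aryl oxygen only, to the lithium 2-silylphenoxide F6, which PhNTf2 converts into 3,5-dimethoxy-6-(trimethylsilyl)-2,4-bis[(trimethylsilyloxy)methyl]phenyl trifluoromethanesulfonate F7. Acetic acid in THF/water should free the two benzylic alcohols to the diol F3 already described, and MnO2 in CH2Cl2 should oxidise it to the dialdehyde, rejoining the route at 12.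

**Further compounds**
F1 | step 10 | 2,4-bis[(6-ethyl-4-hydroxy-5-methyl-2-oxo-2H-pyran-3-yl)methyl]-3,5-dimethoxyphenol | COc1cc(O)c(Cc2c(O)c(C)c(CC)oc2=O)c(OC)c1Cc1c(O)c(C)c(CC)oc1=O
F2 | step 10 | 2,4-bis[(6-ethyl-4-methoxy-5-methyl-2-oxo-2H-pyran-3-yl)methyl]-3,5-dimethoxyphenol | COc1cc(O)c(Cc2c(OC)c(C)c(CC)oc2=O)c(OC)c1Cc1c(OC)c(C)c(CC)oc1=O
F3 | step 8 | 2,4-bis(hydroxymethyl)-3,5-dimethoxy-6-(trimethylsilyl)phenyl trifluoromethanesulfonate | COc1c([Si](C)(C)C)c(OS(=O)(=O)C(F)(F)F)c(CO)c(OC)c1CO
F4 | step 5 | 2-bromo-4,6-bis(hydroxymethyl)-3,5-dimethoxyphenol | COc1c(Br)c(O)c(CO)c(OC)c1CO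
F5 | step 5 | {2-bromo-3,5-dimethoxy-4,6-bis[(trimethylsilyloxy)methyl]phenoxy}trimethylsilane | COc1c(Br)c(O[Si](C)(C)C)c(CO[Si](C)(C)C)c(OC)c1CO[Si](C)(C)C
F6 | step 5 | lithium 3,5-dimethoxy-6-(trimethylsilyl)-2,4-bis[(trimethylsilyloxy)methyl]phenoxide | [Li+].COc1c([Si](C)(C)C)c([O-])c(CO[Si](C)(C)C)c(OC)c1CO[Si](C)(C)C
F7 | step 5 | 3,5-dimethoxy-6-(trimethylsilyl)-2,4-bis[(trimethylsilyloxy)methyl]phenyl trifluoromethanesulfonate | COc1c([Si](C)(C)C)c(OS(=O)(=O)C(F)(F)F)c(CO[Si](C)(C)C)c(OC)c1CO[Si](C)(C)C
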